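## Retrosynthetic overview
1. The target is read as (4S,5S,6R), with 4-OH trans to the oxirane oxygen. The last bonds made are the C7′–N amide to 2-amino-3-hydroxycyclopent-2-enone and C3′=C4′ (Horner–Wadsworth–Emmons on a C4-bound (E)-enal). Ketal and silyl removal follow.
2. The enal comes from an allyl phenyl sulfide by a sulfoxide–sulfenate [2,3] shift. The sulfide comes from Wittig methylenation of a lactol.
3. The trans hydroxy-epoxide comes from the cis one by double inversion. The side-arm carboxyl opens the first oxirane at C5 (γ-lactone), 6-OH is mesylated, and O-5 released from the lactol closes the second oxirane at C6.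
4. Key C4–C1′ bond: aldol addition of dilithiated (phenylsulfanyl)acetic acid to the C4 ketone of an enantioenriched epoxyquinone monoketal, anti to the oxirane.
5. Ring order: carbocycle from 2,5-dimethoxyaniline (oxidative dearomatisation), then first oxirane, then temporary γ-lactone, then second oxirane. The cyclopentenone ring is bought as cyclopentane-1,3-dione.

**Numbering.** Ring C1 is the ketal/ketone carbon, C2 bears N, C3 is CH, C4 is the carbinol carbon, and C5/C6 are the oxirane carbons (C5 next to C4). The lower chain is C1′–C7′. "Trienoyl" means (2E,4E,6E)-10-methylundeca-2,4,6-trienoyl.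

**Assumption 1.** N-Benzylcinchoninium chloride gives the (5R,6S)-epoxide 14. If the sense is opposite, the pseudo-enantiomeric N-benzylcinchonidinium chloride is used instead.

**Assumption 2.** The sulfur-bearing C1′ (19–26) and the lactol carbon (23) are inconsequential epimer mixtures that disappear later, so they carry no descriptor.

## Route

Step 1
Reactants: 1 4-methylpentan-1-ol
Product: 2 4-methylpentanal
Conditions: TEMPO (5 mol %), PhI(OAc)2 (1.1 equiv), CH2Cl2, rt
Reagents that add atoms: none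
Why: Oxoammonium (TEMPO) oxidation of an unhindered primary alcohol stops at the aldehyde.

Step 2
Reactants: 2 4-methylpentanal; 3 triethyl phosphonoacetate
Product: 4 ethyl (E)-6-methylhept-2-enoate
Conditions: NaH, THF, 0 °C to rt
Reagents that add atoms: none
Why: Horner–Wadsworth–Emmons olefination with a stabilised phosphonate gives the (E)-enoate from an unbranched aldehyde.

Step 3
Reactants: 4 ethyl (E)-6-methylhept-2-enoate
Product: 5 (E)-6-methylhept-2-en-1-ol
Conditions: i-Bu2AlH (2.2 equiv), CH2Cl2, −78 °C; aq. potassium sodium tartrate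
Reagents that add atoms: none
Why: 1,2-Reduction of the enoate by the aluminium hydride leaves the C=C untouched.

Step 4
Reactants: 5 (E)-6-methylhept-2-en-1-ol
Product: 6 (E)-6-methylhept-2-enal
Conditions: MnO2 (15 equiv), CH2Cl2, rt
Reagents that add atoms: none
Why: MnO2 oxidises allylic alcohols selectively and without E/Z scrambling.

Step 5
Reactants: 6 (E)-6-methylhept-2-enal; 7 triethyl 4-phosphonocrotonate
Product: 8 ethyl (2E,4E,6E)-10-methylundeca-2,4,6-trienoate
Conditions: LiN(SiMe3)2, THF, −78 to 0 °C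
Reagents that add atoms: none
Why: Vinylogous Horner–Wadsworth–Emmons olefination of an enal sets the new C4=C5 bond E, and the minor Z isomer is removed by chromatography.

Step 6
Reactants: 8 ethyl trienoate
Product: 9 (2E,4E,6E)-10-methylundeca-2,4,6-trienoic acid
Conditions: LiOH, THF/MeOH/H2O, rt; 1 M HCl
Reagents that add atoms: lithium hydroxide, [Li+].[OH-]
Why: Plain saponification, to which the all-E triene ester is stable at room temperature.

Step 7
Reactants: 9 trienoic acid
Product: 10 (2E,4E,6E)-10-methylundeca-2,4,6-trienoyl chloride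
Conditions: (COCl)2, DMF (cat.), CH2Cl2, 0 °C to rt, used crude
Reagents that add atoms: oxalyl chloride, O=C(Cl)C(=O)Cl
Why: Vilsmeier-type activation gives the acid chloride under mild conditions without isomerising the triene.

Step 8
Reactants: 11 2,5-dimethoxyaniline
Product: 12 tert-butyl N-(2,5-dimethoxyphenyl)carbamate
Conditions: Boc2O, THF, reflux
Reagents that add atoms: di-tert-butyl dicarbonate, CC(C)(C)OC(=O)OC(=O)OC(C)(C)C
Why: Carbamate formation gives crystalline later intermediates and an N–H acidic enough for step 11.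

Step 9
Reactants: 12 Boc-anilide
Product: 13 tert-butyl N-(6,6-dimethoxy-3-oxocyclohexa-1,4-dien-1-yl)carbamate (quinone monoketal, ketal next to C–N)
Conditions: PhI(OAc)2 (1.1 equiv), MeOH, 0 °C; aq. NaHCO3 work-up
Reagents that add atoms: methanol, CO; water, O
Why: In this hypervalent-iodine oxidative dearomatisation methanol adds ipso at the methoxy carbon ortho to N and the para methoxy carbon is hydrolysed to the ketone on work-up.

Step 10
Reactants: 13 quinone monoketal
Product: 14 (5R,6S)-epoxy ketone, tert-butyl N-[(1R,6S)-5,5-dimethoxy-2-oxo-7-oxabicyclo[4.1.0]hept-3-en-4-yl]carbamate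
Conditions: t-BuOOH, 1 M aq. NaOH, N-benzylcinchoninium chloride (10–20 mol %), toluene, rt, several days; recrystallise to ≥98 % ee
Reagents that add atoms: tert-butyl hydroperoxide, CC(C)(C)OO
Why: In this Weitz–Scheffer epoxidation under chiral phase-transfer catalysis only the unsubstituted enone C=C is electrophilic (the other is a vinylogous carbamate), the chiral ion pair selects one face and sets C5 (R) and C6 (S), and recrystallisation raises the ee.

Step 11
Reactants: 14 (5R,6S)-epoxy ketone; 10 trienoyl chloride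
Product: 15 N-Boc-N-trienoyl imide of the (5R,6S)-epoxy ketone
Conditions: LiOt-Bu (1.05 equiv), THF, −78 °C; then 10, −78 to 0 °C
Reagents that add atoms: none
Why: The N–H of 14 is a vinylogous imide, so its lithium salt is N-acylated cleanly, whereas the free vinylogous amide would be too poor a nucleophile.

Step 12
Reactants: 15 N-Boc imide
Product: 16 (2E,4E,6E)-N-[(1R,6S)-5,5-dimethoxy-2-oxo-7-oxabicyclo[4.1.0]hept-3-en-4-yl]-10-methylundeca-2,4,6-trienamide
Conditions: TFA (10 equiv), dry CH2Cl2, 0 °C, 30 min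
Reagents that add atoms: none
Why: Acidolysis of the Boc group of an acyl carbamate is fast at 0 °C, and without water the electron-poor ketal, the oxirane and the triene are left alone.

Step 13 (key step)
Reactants: 16 N–H trienamide epoxy ketone; 17 (phenylsulfanyl)acetic acid
Product: 19 (4S,5R,6S)-β-hydroxy acid, via dilithium enediolate 18 (not isolated)
Conditions: 17 (3.2 equiv), LiN(i-Pr)2 (6.5 equiv), THF, 0 °C; 16, −78 °C, 1 h; AcOH quench at −78 °C
Reagents that add atoms: none
Why: In this Ivanov-type aldol addition the first equivalent of 18 only removes the amide N–H and the next adds 1,2 to the activated α,β-epoxy ketone from the face opposite the oxirane oxygen, which sets C4 as S with 4-OH cis and the side arm trans to the oxirane.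

Step 14
Reactants: 19 β-hydroxy acid
Product: 20 (4S,5S,6S)-hydroxy-γ-lactone (C2′ carboxyl bound to O-5; O-5 and C1′ on one face, 4-OH and 6-OH on the other)
Conditions: pyridinium p-toluenesulfonate (10 mol %), dry CH2Cl2, rt
Reagents that add atoms: none
Why: In this acid-catalysed 5-exo-tet lactonisation the carboxyl lies opposite the oxirane oxygen and opens it at C5 by SN2 with inversion (C5 becomes S), which frees 6-OH while the anhydrous mild acid spares the ketal.

Step 15
Reactants: 20 hydroxy lactone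
Product: 21 6-O-mesyl lactone
Conditions: MsCl (1.2 equiv), Et3N, CH2Cl2, −20 to 0 °C
Reagents that add atoms: methanesulfonyl chloride, CS(=O)(=O)Cl
Why: Sulfene-type mesylation takes only the secondary 6-OH because the tertiary 4-OH reacts far more slowly.

Step 16
Reactants: 21 6-O-mesyl lactone
Product: 22 4-O-triethylsilyl 6-O-mesyl lactone
Conditions: Et3SiOTf (2.5 equiv), 2,6-lutidine, CH2Cl2, −78 to 0 °C
Reagents that add atoms: triethylsilyl triflate, CC[Si](CC)(CC)OS(=O)(=O)C(F)(F)F
Why: Silyl triflate caps the tertiary alcohol so that no C4 alkoxide can later cause retro-aldol cleavage or Payne migration, and the lutidine-buffered reagent leaves the ketal intact.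

Step 17
Reactants: 22 silylated mesyl lactone
Product: 23 lactol (C2′ hemiacetal)
Conditions: i-Bu2AlH (2.5 equiv), toluene/CH2Cl2, −78 °C; aq. potassium sodium tartrate
Reagents that add atoms: none
Why: Partial reduction of a γ-lactone stops at the aluminium lactolate at −78 °C, one equivalent being taken by the amide N–H while mesylate, ketal and sulfide are inert.

Step 18
Reactants: 23 lactol
Product: 25 (4S,5S,6R)-allyl phenyl sulfide, via epoxy aldehyde 24 (not isolated)
Conditions: Ph3PCH3Br (5 equiv), KN(SiMe3)2 (4.8 equiv), THF, −78 °C to rt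
Reagents that add atoms: methyltriphenylphosphonium bromide, C[P+](c1ccccc1)(c1ccccc1)c1ccccc1.[Br-]
Why: In this lactol Wittig methylenation, opening of the lactolate frees the O-5 alkoxide antiperiplanar to the C6 mesylate, it closes the new oxirane by SN2 with inversion at C6 (now R, oxirane trans to O-4), and the unmasked aldehyde is trapped at once by Ph3P=CH2.

Step 19
Reactants: 25 allyl phenyl sulfide
Product: 28 (E)-allylic alcohol, via allyl sulfoxide 26 (not isolated), via allyl sulfenate 27 (not isolated)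
Conditions: mCPBA (1.0 equiv), NaHCO3, CH2Cl2, −78 °C; then Et2NH, MeOH, rt to 40 °C
Reagents that add atoms: 3-chloroperoxybenzoic acid, OOC(=O)c1cccc(Cl)c1
Why: Chemoselective sulfide oxidation followed by Mislow–Evans [2,3]-sigmatropic rearrangement and thiophilic cleavage gives the primary alcohol, with the bulky C4 group enforcing E geometry at C1′=C2′ and erasing the C1′ centre.

Step 20
Reactants: 28 (E)-allylic alcohol
Product: 29 (E)-enal
Conditions: MnO2 (20 equiv), CH2Cl2, rt
Reagents that add atoms: none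
Why: This neutral allylic oxidation touches neither enamide, oxirane, ketal nor silyl ether.

Step 21
Reactants: 29 (E)-enal; 7 triethyl 4-phosphonocrotonate
Product: 30 ethyl (2′E,4′E,6′E)-heptatrienoate on C4
Conditions: 7 (2.5 equiv), LiN(SiMe3)2 (2.4 equiv), THF, −78 to 0 °C
Reagents that add atoms: none
Why: Vinylogous Horner–Wadsworth–Emmons olefination sets C3′=C4′ E and brings in C5′=C6′ E, the excess anion covering the amide N–H.

Step 22
Reactants: 30 ethyl heptatrienoate
Product: 31 heptatrienoic acid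
Conditions: LiOH (5 equiv), THF/MeOH/H2O, rt; 0.5 M HCl to pH 4, 0 °C
Reagents that add atoms: lithium hydroxide, [Li+].[OH-]
Why: Saponification is done while C1 is still a ketal and O-4 is silylated, so there is no base-sensitive epoxy enone and no free alkoxide.

Step 23
Reactants: 32 cyclopentane-1,3-dione
Product: 33 2-(hydroxyimino)cyclopentane-1,3-dione
Conditions: NaNO2, aq. HCl, 0 °C
Reagents that add atoms: sodium nitrite, [Na+].[O-]N=O
Why: Nitrosation of the enolised 1,3-dione at C2 gives the oxime tautomer.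

Step 24
Reactants: 33 oxime
Product: 34 2-amino-3-hydroxycyclopent-2-en-1-one hydrochloride
Conditions: H2 (1 atm), Pd/C, HCl, MeOH, rt
Reagents that add atoms: hydrogen chloride, Cl
Why: Catalytic hydrogenation of the oxime in acid gives the amine, stored as its stable hydrochloride.

Step 25
Reactants: 31 heptatrienoic acid; 34 aminocyclopentenone hydrochloride
Product: 36 protected bis-amide (C1 dimethyl ketal and 4-O-triethylsilyl ether), via mixed anhydride 35 (not isolated)
Conditions: i-BuOCOCl, N-methylmorpholine, THF, −20 °C; then 34, N-methylmorpholine, DMF, −20 °C to rt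
Reagents that add atoms: none
Why: Mixed carbonic anhydride amidation is nearly neutral yet reactive enough for this weakly nucleophilic amine, and any O-acyl product shifts to N.

Step 26
Reactants: 36 protected bis-amide
Product: 37 4-O-triethylsilyl epoxy enone
Conditions: TFA/H2O/CH2Cl2 (1:1:20), 0 °C
Reagents that add atoms: water, O
Why: Acid hydrolysis of the dimethyl ketal unveils the enone, after which C4 can no longer ionise, and any material that also loses silicon converges in step 27.

Step 27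
Reactants: 37 4-O-triethylsilyl epoxy enone
Product: 38 target, (4S,5S,6R)
Conditions: HF·pyridine, pyridine, THF, 0 °C to rt; pH 7 buffer work-up, exclusion of light
Reagents that add atoms: none
Why: Buffered fluoride desilylation frees 4-OH without ever forming an alkoxide, so the trans hydroxy-epoxide cannot undergo Payne rearrangement.

## Compound list
1 | 4-methylpentan-1-ol | CC(C)CCCO | starting material
2 | 4-methylpentanal | CC(C)CCC=O | intermediate
3 | triethyl phosphonoacetate | CCOC(=O)CP(=O)(OCC)OCC | starting material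
4 | ethyl (E)-6-methylhept-2-enoate | CC(C)CC/C=C/C(=O)OCC | intermediate
5 | (E)-6-methylhept-2-en-1-ol | CC(C)CC/C=C/CO | intermediate
6 | (E)-6-methylhept-2-enal | CC(C)CC/C=C/C=O | intermediate
7 | triethyl 4-phosphonocrotonate | CCOC(=O)/C=C/CP(=O)(OCC)OCC | starting material
8 | ethyl (2E,4E,6E)-10-methylundeca-2,4,6-trienoate | CC(C)CC/C=C/C=C/C=C/C(=O)OCC | intermediate
9 | (2E,4E,6E)-10-methylundeca-2,4,6-trienoic acid | CC(C)CC/C=C/C=C/C=C/C(=O)O | intermediate
10 | (2E,4E,6E)-10-methylundeca-2,4,6-trienoyl chloride | CC(C)CC/C=C/C=C/C=C/C(=O)Cl | intermediate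
11 | 2,5-dimethoxyaniline | COc1ccc(OC)c(N)c1 | starting material
12 | tert-butyl N-(2,5-dimethoxyphenyl)carbamate | COc1ccc(OC)c(NC(=O)OC(C)(C)C)c1 | intermediate
13 | tert-butyl N-(6,6-dimethoxy-3-oxocyclohexa-1,4-dien-1-yl)carbamate | CC(C)(C)OC(=O)NC1=CC(=O)C=CC1(OC)OC | intermediate
14 | tert-butyl N-[(1R,6S)-5,5-dimethoxy-2-oxo-7-oxabicyclo[4.1.0]hept-3-en-4-yl]carbamate (5R,6S) | CC(C)(C)OC(=O)NC1=CC(=O)[C@@H]2O[C@@H]2C1(OC)OC | intermediate
15 | N-Boc-N-trienoyl imide of the (5R,6S)-epoxy ketone | CC(C)CC/C=C/C=C/C=C/C(=O)N(C(=O)OC(C)(C)C)C1=CC(=O)[C@@H]2O[C@@H]2C1(OC)OC | intermediate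
16 | N–H trienamide of the (5R,6S)-epoxy ketone | CC(C)CC/C=C/C=C/C=C/C(=O)NC1=CC(=O)[C@@H]2O[C@@H]2C1(OC)OC | intermediate
17 | (phenylsulfanyl)acetic acid | OC(=O)CSc1ccccc1 | starting material
18 | dilithium enediolate of 17 | [Li+].[Li+].[O-]C([O-])=CSc1ccccc1 | intermediate (not isolated)
19 | (4S,5R,6S)-β-hydroxy acid: 2-(phenylsulfanyl)acetic acid bound through C1′ to C4; 4-OH cis to the oxirane, C1′ epimers | CC(C)CC/C=C/C=C/C=C/C(=O)NC1=C[C@@](O)(C(Sc3ccccc3)C(=O)O)[C@@H]2O[C@@H]2C1(OC)OC | intermediate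
20 | (4S,5S,6S)-hydroxy-γ-lactone, cis-fused at C4/C5, 6-OH free | CC(C)CC/C=C/C=C/C=C/C(=O)NC1=C[C@@]2(O)C(Sc3ccccc3)C(=O)O[C@H]2[C@H](O)C1(OC)OC | intermediate
21 | 6-O-mesyl lactone | CC(C)CC/C=C/C=C/C=C/C(=O)NC1=C[C@@]2(O)C(Sc3ccccc3)C(=O)O[C@H]2[C@H](OS(C)(=O)=O)C1(OC)OC | intermediate
22 | 4-O-triethylsilyl 6-O-mesyl lactone | CC(C)CC/C=C/C=C/C=C/C(=O)NC1=C[C@@]2(O[Si](CC)(CC)CC)C(Sc3ccccc3)C(=O)O[C@H]2[C@H](OS(C)(=O)=O)C1(OC)OC | intermediate
23 | lactol of 22 | CC(C)CC/C=C/C=C/C=C/C(=O)NC1=C[C@@]2(O[Si](CC)(CC)CC)C(Sc3ccccc3)C(O)O[C@H]2[C@H](OS(C)(=O)=O)C1(OC)OC | intermediate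
24 | (4S,5S,6R)-epoxy aldehyde, 2-(phenylsulfanyl)acetaldehyde unit on C4, oxirane trans to O-4 | CC(C)CC/C=C/C=C/C=C/C(=O)NC1=C[C@@](O[Si](CC)(CC)CC)(C(Sc3ccccc3)C=O)[C@H]2O[C@H]2C1(OC)OC | intermediate (not isolated)
25 | (4S,5S,6R)-allyl phenyl sulfide, 1-(phenylsulfanyl)prop-2-enyl on C4 | CC(C)CC/C=C/C=C/C=C/C(=O)NC1=C[C@@](O[Si](CC)(CC)CC)(C(Sc3ccccc3)C=C)[C@H]2O[C@H]2C1(OC)OC | intermediate
26 | allyl phenyl sulfoxide | CC(C)CC/C=C/C=C/C=C/C(=O)NC1=C[C@@](O[Si](CC)(CC)CC)(C(C=C)S(=O)c3ccccc3)[C@H]2O[C@H]2C1(OC)OC | intermediate (not isolated)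
27 | (E)-allyl benzenesulfenate | CC(C)CC/C=C/C=C/C=C/C(=O)NC1=C[C@@](O[Si](CC)(CC)CC)(/C=C/COSc3ccccc3)[C@H]2O[C@H]2C1(OC)OC | intermediate (not isolated)
28 | (4S,5S,6R)-(E)-allylic alcohol, (E)-3-hydroxyprop-1-enyl on C4 | CC(C)CC/C=C/C=C/C=C/C(=O)NC1=C[C@@](O[Si](CC)(CC)CC)(/C=C/CO)[C@H]2O[C@H]2C1(OC)OC | intermediate
29 | (E)-enal, (E)-3-oxoprop-1-enyl on C4 | CC(C)CC/C=C/C=C/C=C/C(=O)NC1=C[C@@](O[Si](CC)(CC)CC)(/C=C/C=O)[C@H]2O[C@H]2C1(OC)OC | intermediate
30 | ethyl (2E,4E,6E)-hepta-2,4,6-trienoate bound through C7 to C4 | CC(C)CC/C=C/C=C/C=C/C(=O)NC1=C[C@@](O[Si](CC)(CC)CC)(/C=C/C=C/C=C/C(=O)OCC)[C@H]2O[C@H]2C1(OC)OC | intermediate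
31 | corresponding heptatrienoic acid | CC(C)CC/C=C/C=C/C=C/C(=O)NC1=C[C@@](O[Si](CC)(CC)CC)(/C=C/C=C/C=C/C(=O)O)[C@H]2O[C@H]2C1(OC)OC | intermediate
32 | cyclopentane-1,3-dione | O=C1CCC(=O)C1 | starting material
33 | 2-(hydroxyimino)cyclopentane-1,3-dione | O=C1CCC(=O)C1=NO | intermediate
34 | 2-amino-3-hydroxycyclopent-2-en-1-one hydrochloride | NC1=C(O)CCC1=O.Cl | intermediate
35 | isobutyl carbonic mixed anhydride of 31 | CC(C)CC/C=C/C=C/C=C/C(=O)NC1=C[C@@](O[Si](CC)(CC)CC)(/C=C/C=C/C=C/C(=O)OC(=O)OCC(C)C)[C@H]2O[C@H]2C1(OC)OC | intermediate (not isolated)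
36 | protected bis-amide (C1 dimethyl ketal, 4-O-triethylsilyl) | CC(C)CC/C=C/C=C/C=C/C(=O)NC1=C[C@@](O[Si](CC)(CC)CC)(/C=C/C=C/C=C/C(=O)NC3=C(O)CCC3=O)[C@H]2O[C@H]2C1(OC)OC | intermediate
37 | 4-O-triethylsilyl epoxy enone | CC(C)CC/C=C/C=C/C=C/C(=O)NC1=C[C@@](O[Si](CC)(CC)CC)(/C=C/C=C/C=C/C(=O)NC3=C(O)CCC3=O)[C@H]2O[C@H]2C1=O | intermediate
38 | CNP0304685.4, (4S,5S,6R) | CC(C)CC/C=C/C=C/C=C/C(=O)NC1=C[C@@](O)(/C=C/C=C/C=C/C(=O)NC2=C(O)CCC2=O)[C@H]2O[C@H]2C1=O | target

## Counts and risks
Total step count: 27.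
Longest linear sequence: 22 steps (steps 1–7, 11–22 and 25–27, from 1 to 38).

**Step 13.** The lithium amidate formed from 16 may deactivate the ketone, or the aldolate may revert. The fallback sets out from 15 and comes back at 20. Step 12 is omitted and the aprotic, more electrophilic imide 15 serves as the acceptor. Treatment with 1.2 equiv of 18 at −90 °C and a cold AcOH quench gives the N-Boc β-hydroxy acid F1. Pyridinium p-toluenesulfonate in CH2Cl2 converts it into the N-Boc hydroxy lactone F2. TFA in dry CH2Cl2 at 0 °C then removes the Boc group to give 20.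

**Step 18.** The free α-sulfanyl aldehyde may enolise and expel the silyloxy group, or the silyl group may migrate to O-5 in the basic aprotic medium. The fallback sets out from 22 and comes back at 25, and it separates the two events. K2CO3 in MeOH at 0 °C opens the lactone, and the O-5 alkoxide closes the oxirane in protic medium to give the epoxy methyl ester F3. i-Bu2AlH at −78 °C gives aldehyde 24, which is now isolated. Non-basic titanium carbene methylenation with Cp2Ti(CH2)(Cl)AlMe2 in THF/toluene/pyridine at −40 to 0 °C gives 25.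

**Step 25.** The amine of 34 is a poor nucleophile and the advanced acid is precious. The fallback sets out from 29 and comes back at 36, and it forms the amide on a small robust acid. LiOH hydrolysis of 7 gives (E)-4-(diethoxyphosphoryl)but-2-enoic acid F4. Its isobutyl mixed anhydride acylates 34 to give the phosphonate amide F5. The trianion of F5 (LiN(SiMe3)2, 3.1 equiv, THF, −78 to 0 °C) then olefinates enal 29 directly to 36, so steps 21, 22 and 25 are no longer needed.

## Further compounds
F1 | step 13 | N-Boc (4S,5R,6S)-β-hydroxy acid | CC(C)CC/C=C/C=C/C=C/C(=O)N(C(=O)OC(C)(C)C)C1=C[C@@](O)(C(Sc3ccccc3)C(=O)O)[C@@H]2O[C@@H]2C1(OC)OC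
F2 | step 13 | N-Boc (4S,5S,6S)-hydroxy lactone | CC(C)CC/C=C/C=C/C=C/C(=O)N(C(=O)OC(C)(C)C)C1=C[C@@]2(O)C(Sc3ccccc3)C(=O)O[C@H]2[C@H](O)C1(OC)OC
F3 | step 18 | (4S,5S,6R)-epoxy methyl ester | CC(C)CC/C=C/C=C/C=C/C(=O)NC1=C[C@@](O[Si](CC)(CC)CC)(C(Sc3ccccc3)C(=O)OC)[C@H]2O[C@H]2C1(OC)OC
F4 | step 25 | (E)-4-(diethoxyphosphoryl)but-2-enoic acid | CCOP(=O)(C/C=C/C(=O)O)OCC
F5 | step 25 | diethyl [(E)-4-[(2-hydroxy-5-oxocyclopent-1-en-1-yl)amino]-4-oxobut-2-enyl]phosphonate | CCOP(=O)(C/C=C/C(=O)NC1=C(O)CCC1=O)OCC
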